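The route rests on opening the dihydropyran ring (O1, C2, C3, C4, C4a, C8a) at C4–C4a and C3–C2, which frees the C3–C4 bridge as a vinyl group on boron. The feature exploited is that C4 joins arene carbon C4a while the carbinol C3 joins the quaternary C2, the exact pattern of an enantioselective three-component conjunctive cross-coupling. The precursor is a bis(alkenyl)boronate, made in the flask from vinylboronic pinacol ester and isopropenylmagnesium bromide, plus a MOM-protected 3-bromo-2-hydroxy-4-methoxyacetophenone. Palladium delivers the aryl group to C4 as isopropenyl migrates from boron to C3; retentive oxidation gives the (R)-carbinol. Phenol-to-alkene 6-exo closure and a Claisen–Schmidt condensation finish.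

Key step: step 3

Assumption: chroman numbering (O1 to C8a) is used for these atoms in open-chain precursors too. Both antipodes of the ferrocenyl bisphosphine are commercial, and the one that gives the (R)-boronate is meant, to be confirmed on 9 by Mosher ester analysis.

Step 1
Reactants: 1 2-bromo-1,3-dimethoxybenzene
Product: 3 1-(3-bromo-2-hydroxy-4-methoxyphenyl)ethanone, via dimethoxy ketone 2 (not isolated)
Conditions: AcCl, AlCl3 (2.5 equiv), CH2Cl2, 0 °C to reflux; then aq HCl
Reagents that add atoms: acetyl chloride CC(=O)Cl
Why: Friedel–Crafts acylation goes to C4 of 1 (para to one methoxy group and ortho to the other, C4 and C6 being equivalent), and excess AlCl3 chelated to the new ketone then cleaves only the crowded ortho methoxy group (chelation-assisted aryl methyl ether cleavage), no stereocenter being involved.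

Step 2
Reactants: 3 1-(3-bromo-2-hydroxy-4-methoxyphenyl)ethanone
Product: 4 1-[3-bromo-4-methoxy-2-(methoxymethoxy)phenyl]ethanone
Conditions: NaH, DMF, 0 °C; then MOMCl, 0 °C to rt
Reagents that add atoms: chloromethyl methyl ether (MOMCl) COCCl
Why: Williamson-type O-alkylation of the sodium phenoxide with MOMCl gives the acetal ether, which masks the acidic chelated phenol that would otherwise protonate boronate 7 and undergo Dakin-type cleavage in the alkaline peroxide of step 3.

Step 3
Reactants: 4 1-[3-bromo-4-methoxy-2-(methoxymethoxy)phenyl]ethanone, 5 vinylboronic acid pinacol ester, 6 isopropenylmagnesium bromide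
Product: 9 (R)-1-[3-(2-hydroxy-3-methylbut-3-en-1-yl)-4-methoxy-2-(methoxymethoxy)phenyl]ethanone, via sodium bis(alkenyl)boronate 7 (not isolated), via allylboronate 8 (not isolated)
Conditions: 5 (1.3 equiv), 6 (1.25 equiv), NaOTf (2.5 equiv), THF, 0 °C to rt; then 4, Pd(OAc)2 (3 mol %), 2,2'-bis[(dimethylamino)(phenyl)methyl]-1,1'-bis[bis(4-methoxy-3,5-dimethylphenyl)phosphino]ferrocene (MandyPhos type, single antipode, 3.6 mol %), THF/DMSO, 60 °C; then 3 M NaOH, 30% H2O2, 0 °C to rt
Reagents that add atoms: hydrogen peroxide OO
Why: Grignard 6 adds to the boron of 5 (NaOTf drives boronate formation to completion, so no free carbanion meets the ketone of 4) to give 7; zerovalent palladium inserts into the C–Br bond of 4, sodium ion strips the bromide, and the cationic divalent arylpalladium binds the unsubstituted vinyl group of 7, which triggers a 1,2-metallate shift of the isopropenyl group from boron to the boron-bearing carbon anti to palladium (C3–C2 bond), after which C(sp2)–C(sp3) reductive elimination joins C4 to arene carbon C4a. The closest known reaction type is the enantioselective palladium-catalysed conjunctive cross-coupling of bis(alkenyl)boronates, including its Grignard/NaOTf variant for aryl bromides. No ring is closed in this step, ring closure being left to step 5. The only new stereocenter, C3, is set by the chiral bisphosphine, which dictates the face of the vinyl group that palladium binds, and the stereospecific anti migration and the retentive peroxide oxidation of the C–B bond carry that choice into (R)-9. The step must choose between the two alkenyl groups, which the boronate secures because the less hindered vinyl group is the better ligand for palladium while the more substituted isopropenyl group migrates, and the conjunctive path must outrun direct Suzuki-type alkenyl transfer, which the wide-bite-angle ligand and halide-free cationic palladium favour. The two ortho oxygen substituents of 4 slow oxidative addition but speed the final reductive elimination, and pinacol allylboronate 8 should add to the hindered electron-rich aryl ketone only slowly at this temperature.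

Step 4
Reactants: 9 (R)-1-[3-(2-hydroxy-3-methylbut-3-en-1-yl)-4-methoxy-2-(methoxymethoxy)phenyl]ethanone
Product: 10 (R)-1-[2-hydroxy-3-(2-hydroxy-3-methylbut-3-en-1-yl)-4-methoxyphenyl]ethanone
Conditions: HCl (cat.), MeOH, rt to 40 °C
Reagents that add atoms: none
Why: Acid-catalysed acetal exchange (MOM cleavage): the aryl MOM acetal, crowded between two ortho substituents and releasing a chelated phenol, is lost to methanol under conditions too mild to ionise the secondary allylic alcohol, so the alkene and the (R)-carbinol persist.

Step 5
Reactants: 10 (R)-1-[2-hydroxy-3-(2-hydroxy-3-methylbut-3-en-1-yl)-4-methoxyphenyl]ethanone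
Product: 12 1-[(3R)-3-hydroxy-5-methoxy-2,2-dimethyl-3,4-dihydro-2H-chromen-8-yl]ethanone, via organomercurial 11 (not isolated)
Conditions: Hg(OAc)2, THF, rt; then 3 M NaOH, NaBH4 (0.5 equiv), 0 °C
Reagents that add atoms: none
Why: Intramolecular oxymercuration–demercuration: divalent mercury activates the 1,1-disubstituted alkene without a free carbocation, the phenol oxygen attacks the more substituted carbon C2 in a 6-exo-trig Markovnikov closure, hydride then replaces mercury much faster than it attacks the electron-rich aryl ketone, the transient C2 stereocenter vanishes as CH2Hg becomes the second methyl group, and C3 is never touched so (R) is kept.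

Step 6
Reactants: 12 1-[(3R)-3-hydroxy-5-methoxy-2,2-dimethyl-3,4-dihydro-2H-chromen-8-yl]ethanone, 13 4-hydroxybenzaldehyde
Product: 14 (E)-1-[(3R)-3-hydroxy-5-methoxy-2,2-dimethyl-3,4-dihydro-2H-chromen-8-yl]-3-(4-hydroxyphenyl)prop-2-en-1-one
Conditions: KOH (50% aq), EtOH, rt to 50 °C; then aq HCl
Reagents that add atoms: none
Why: Claisen–Schmidt condensation (aldol addition then E1cB dehydration): the methyl ketone enolate of 12 adds to 13 and dehydration gives the conjugated, thermodynamically preferred (E)-enone, the etherified ring oxygen rules out flavanone formation, and C3 carries no acidifying neighbour so its configuration holds.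

Compound list
1 | 2-bromo-1,3-dimethoxybenzene | COc1cccc(OC)c1Br | starting material
2 | 1-(3-bromo-2,4-dimethoxyphenyl)ethanone | CC(=O)c1ccc(OC)c(Br)c1OC | intermediate
3 | 1-(3-bromo-2-hydroxy-4-methoxyphenyl)ethanone | CC(=O)c1ccc(OC)c(Br)c1O | intermediate
4 | 1-[3-bromo-4-methoxy-2-(methoxymethoxy)phenyl]ethanone | CC(=O)c1ccc(OC)c(Br)c1OCOC | intermediate
5 | vinylboronic acid pinacol ester | C=CB1OC(C)(C)C(C)(C)O1 | starting material
6 | isopropenylmagnesium bromide | CC(=C)[Mg]Br | starting material
7 | sodium isopropenyl(vinyl)(pinacolato)boronate | [Na+].C=C[B-]1(C(C)=C)OC(C)(C)C(C)(C)O1 | intermediate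
8 | (R)-1-{4-methoxy-2-(methoxymethoxy)-3-[3-methyl-2-(4,4,5,5-tetramethyl-1,3,2-dioxaborolan-2-yl)but-3-en-1-yl]phenyl}ethanone | CC(=O)c1ccc(OC)c(C[C@@H](B2OC(C)(C)C(C)(C)O2)C(C)=C)c1OCOC | intermediate
9 | (R)-1-[3-(2-hydroxy-3-methylbut-3-en-1-yl)-4-methoxy-2-(methoxymethoxy)phenyl]ethanone | CC(=O)c1ccc(OC)c(C[C@@H](O)C(C)=C)c1OCOC | intermediate
10 | (R)-1-[2-hydroxy-3-(2-hydroxy-3-methylbut-3-en-1-yl)-4-methoxyphenyl]ethanone | CC(=O)c1ccc(OC)c(C[C@@H](O)C(C)=C)c1O | intermediate
11 | 1-[(3R)-2-(acetoxymercuriomethyl)-3-hydroxy-5-methoxy-2-methyl-3,4-dihydro-2H-chromen-8-yl]ethanone (both C2 epimers) | COc1ccc(C(C)=O)c2c1C[C@@H](O)C(C)(C[Hg]OC(C)=O)O2 | intermediate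
12 | 1-[(3R)-3-hydroxy-5-methoxy-2,2-dimethyl-3,4-dihydro-2H-chromen-8-yl]ethanone | COc1ccc(C(C)=O)c2c1C[C@@H](O)C(C)(C)O2 | intermediate
13 | 4-hydroxybenzaldehyde | O=Cc1ccc(O)cc1 | starting material
14 | (E)-1-[(3R)-3-hydroxy-5-methoxy-2,2-dimethyl-3,4-dihydro-2H-chromen-8-yl]-3-(4-hydroxyphenyl)prop-2-en-1-one | COc1ccc(C(=O)/C=C/c2ccc(O)cc2)c2c1C[C@@H](O)C(C)(C)O2 | target

Total step count: 6. Longest linear sequence: 6 steps (from 1 to 14).

Steps most likely to fail

Step 3.
- What may go wrong:
  - Oxidative addition into the electron-rich, doubly ortho-substituted C–Br bond may be slow.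
  - Residual bromide may block alkene binding at palladium.
  - Direct alkenyl transfer may overtake the metallate shift.
  - The allylboronate may add slowly to the aryl ketone during the long heating.
- Fallback: it sets out from 4 and comes back at 12, and it builds the C3 stereocenter by reagent-controlled epoxidation instead. Stille coupling of 4 with tributyl(3-methylbut-2-en-1-yl)stannane under Pd(PPh3)4 in DMF should give the prenyl arene 1-[4-methoxy-2-(methoxymethoxy)-3-(3-methylbut-2-en-1-yl)phenyl]ethanone F1. Shi asymmetric epoxidation follows (the fructose-type ketone antipode that gives the (R)-epoxide, KHSO5, K2CO3, MeCN/dimethoxymethane/aqueous buffer, 0 °C) and should give (R)-1-{3-[(3,3-dimethyloxiran-2-yl)methyl]-4-methoxy-2-(methoxymethoxy)phenyl}ethanone F2. Camphorsulfonic acid in wet CH2Cl2 should then cleave the MOM acetal and let the phenol oxygen open the epoxide at its tertiary carbon (6-endo). The C3–O bond stays untouched, and the product is 12.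

Step 5.
- What may go wrong:
  - Hydride may partly reduce the aryl ketone during demercuration.
  - The ring may reopen by loss of the aryloxy group when the C–Hg bond is reduced.
  - The activated arene position may be mercurated.
- Fallback: it sets out from 10 and comes back at 12 in one operation, and it makes no compound outside the list (F0). It is a cobalt-hydride hydrogen-atom-transfer hydroalkoxylation (radical–polar crossover). The reagents are [N,N'-bis(3,5-di-tert-butylsalicylidene)-1,2-cyclohexanediaminato]cobalt (divalent cobalt, catalytic), N-fluoro-2,4,6-trimethylpyridinium triflate and 1,1,3,3-tetramethyldisiloxane in PhCF3 at rt. Hydrogen is placed on the CH2 terminus and the phenol captures the tertiary centre, with no mercury and no borohydride.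

Step 6.
- What may go wrong: the aldehyde is deactivated as its phenoxide, so the aldol addition may stall and leave room for slow base-induced decay of the partners.
- Fallback: it sets out from 12 and comes back at 14, and it changes to a protected aldehyde. Condensation of 12 with 4-(methoxymethoxy)benzaldehyde (KOH, EtOH, rt) should give (E)-1-[(3R)-3-hydroxy-5-methoxy-2,2-dimethyl-3,4-dihydro-2H-chromen-8-yl]-3-[4-(methoxymethoxy)phenyl]prop-2-en-1-one F3. Brief treatment with HCl in MeOH then releases 14.

Further compounds
F1 | step 3 | 1-[4-methoxy-2-(methoxymethoxy)-3-(3-methylbut-2-en-1-yl)phenyl]ethanone | CC(=O)c1ccc(OC)c(CC=C(C)C)c1OCOC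
F2 | step 3 | (R)-1-{3-[(3,3-dimethyloxiran-2-yl)methyl]-4-methoxy-2-(methoxymethoxy)phenyl}ethanone | CC(=O)c1ccc(OC)c(C[C@H]2OC2(C)C)c1OCOC
F0 | step 5 | none | none
F3 | step 6 | (E)-1-[(3R)-3-hydroxy-5-methoxy-2,2-dimethyl-3,4-dihydro-2H-chromen-8-yl]-3-[4-(methoxymethoxy)phenyl]prop-2-en-1-one | COc1ccc(C(=O)/C=C/c2ccc(OCOC)cc2)c2c1C[C@@H](O)C(C)(C)O2
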